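**Retrosynthetic overview**

1. The allylic hydroxyl comes last, by allylic oxidation of the exocyclic methylene. The ring A bromochloride comes from a spiro cyclohexenone through an α-bromo ketone, methyl addition and a bromine-assisted OH-to-Cl exchange.
2. The spiro cyclohexenone comes from a locally symmetric spiro cyclohexa-2,5-dienone by catalyst-controlled conjugate reduction of one enone arm; this sets the spiro centre.
3. Key disconnection: the spiro C–C bond, made by gold-catalysed dearomative 6-exo-dig cyclisation of a para-(tert-alkyl)phenol onto a terminal alkyne (ring B closure).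
4. The alkynyl phenol is assembled from prenol (enantioselective bromochlorination, then Friedel–Crafts capture of the bromonium ion by a silyl-protected phenol) and 1-(trimethylsilyl)propyne (triflate alkylation).
5. Ring order: ring A enters as the arene, ring B is closed onto its para carbon, then ring A is dearomatised and functionalised.

Assumption: the SMILES is read as (2S,3S,6S,8R,10R)-2,10-dibromo-3-chloro-3,11,11-trimethyl-7-methylidenespiro[5.5]undecan-8-ol; ring A carries Cl, ring B carries OH.

**Route**

Step 1
Reactants: 1 3-methylbut-2-en-1-ol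
Product: 2 (2R)-2-bromo-3-chloro-3-methylbutan-1-ol
Conditions: NBS, ClTi(OiPr)3, Ti(OiPr)4 (10 mol %), Burns' chiral tridentate Schiff-base ligand (20 mol %, the enantiomer that gives 2R), hexanes, −20 °C
Reagents that add atoms: N-bromosuccinimide O=C1CCC(=O)N1Br; chlorotitanium triisopropoxide CC(C)O[Ti](Cl)(OC(C)C)OC(C)C
Why: The titanium-bound allylic alkoxide in the chiral complex takes Br+ from NBS on one alkene face and chloride is delivered from titanium to the tertiary carbon (anti, Markovnikov), so the catalyst sets the bromine-bearing carbon as R; catalytic enantioselective bromochlorination of an allylic alcohol.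

Step 2
Reactants: 3 phenol
Product: 4 (phenoxy)tri(propan-2-yl)silane
Conditions: i-Pr3SiCl, imidazole, DMF, rt
Reagents that add atoms: chlorotri(propan-2-yl)silane CC(C)[Si](Cl)(C(C)C)C(C)C
Why: Imidazole-promoted O-silylation; the bulky silyl ether masks the oxygen and shields the ortho positions for the next step.

Step 3
Reactants: 2 (2R)-2-bromo-3-chloro-3-methylbutan-1-ol; 4 (phenoxy)tri(propan-2-yl)silane
Product: 5 (2S)-2-bromo-3-methyl-3-{4-[tri(propan-2-yl)silyloxy]phenyl}butan-1-ol
Conditions: 4 (3 equiv), (CF3)2CHOH, 0 °C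
Reagents that add atoms: none
Why: In the ionising, non-nucleophilic solvent the tertiary chloride leaves with anchimeric help from the neighbouring bromine, and the bromonium ion is opened at its tertiary carbon by the para position of the aryl silyl ether, which restores the C–Br bond with unchanged configuration (R becomes S only through substituent ranking); solvolytic Friedel–Crafts alkylation.

Step 4
Reactants: 5 (2S)-2-bromo-3-methyl-3-{4-[tri(propan-2-yl)silyloxy]phenyl}butan-1-ol
Product: 6 (2S)-2-bromo-3-methyl-3-{4-[tri(propan-2-yl)silyloxy]phenyl}butyl trifluoromethanesulfonate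
Conditions: Tf2O, 2,6-lutidine, CH2Cl2, −78 °C
Reagents that add atoms: trifluoromethanesulfonic anhydride O=S(=O)(OS(=O)(=O)C(F)(F)F)C(F)(F)F
Why: Low-temperature triflation of the primary alcohol with a hindered base leaves the secondary bromide and the aryl silyl ether untouched; alcohol sulfonylation.

Step 5
Reactants: 6 (2S)-2-bromo-3-methyl-3-{4-[tri(propan-2-yl)silyloxy]phenyl}butyl trifluoromethanesulfonate; 7 1-(trimethylsilyl)prop-1-yne
Product: 9 {(5R)-5-bromo-6-methyl-6-{4-[tri(propan-2-yl)silyloxy]phenyl}hept-1-yn-1-yl}trimethylsilane, via lithiated silylpropyne 8 (not isolated)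
Conditions: 7, n-BuLi, THF, −20 °C; then 6, −78 °C
Reagents that add atoms: none
Why: The propargylic carbon of the lithiated silylpropyne displaces the primary triflate at −78 °C faster than it causes elimination, and no stereocentre is touched; SN2 alkylation of a propargyl anion equivalent.

Step 6
Reactants: 9 {(5R)-5-bromo-6-methyl-6-{4-[tri(propan-2-yl)silyloxy]phenyl}hept-1-yn-1-yl}trimethylsilane
Product: 10 4-[(3R)-3-bromo-2-methylhept-6-yn-2-yl]phenol
Conditions: Bu4NF, AcOH, THF, 0 °C to rt
Reagents that add atoms: none
Why: Fluoride cleaves both the alkynyl C–Si and the aryl O–Si bond, while the acetic acid buffer keeps the phenol protonated so that no phenoxide can attack the neighbouring C–Br carbon; fluoride desilylation.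

Step 7
Reactants: 10 4-[(3R)-3-bromo-2-methylhept-6-yn-2-yl]phenol
Product: 11 (10R)-10-bromo-11,11-dimethyl-7-methylidenespiro[5.5]undeca-1,4-dien-3-one
Conditions: Ph3PAuNTf2 (5 mol %), CH2Cl2 (0.02 M), rt
Reagents that add atoms: none
Why: Proposed new method: the π-acidic monovalent gold complex activates the terminal alkyne, and the para carbon of the phenol attacks its internal carbon anti to gold in a 6-exo-dig ipso-Friedel–Crafts step (favoured by the gem-dimethyl group, whereas ortho attack would need a seven-membered ring); loss of the phenolic proton gives the cross-conjugated dienone and protodeauration of the vinylgold gives the exocyclic methylene, so ring B and the spiro C–C bond form in one catalytic step with the equatorial bromide untouched; the closest known reaction type is the gold-catalysed 5-exo-dig ipso-cyclisation of phenol- or anisole-tethered alkynes to spiro[4.5]decadienones (dearomative hydroarylation, related to the Conia-ene carbocyclisation), not yet shown for a six-membered ring closed onto a carbon flanked by a quaternary centre.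

Step 8
Reactants: 11 (10R)-10-bromo-11,11-dimethyl-7-methylidenespiro[5.5]undeca-1,4-dien-3-one
Product: 13 (6S,10R)-10-bromo-11,11-dimethyl-7-methylidenespiro[5.5]undec-1-en-3-one, via silyl dienol ether 12 (not isolated)
Conditions: Cu(OAc)2 (3 mol %), DTBM-SEGPHOS (3.3 mol %, the enantiomer that gives 6S), (EtO)2MeSiH (1.1 equiv), toluene, −20 °C; then citric acid, MeOH–H2O, 0 °C
Reagents that add atoms: none
Why: The ligated copper hydride adds hydride to the β-carbon of one enone arm from the face away from the gem-dimethyl carbon, and the resulting silyl dienol ether cannot be reduced again; the ligand chirality selects the arm and so fixes the spiro carbon as S; desymmetrising asymmetric conjugate reduction.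

Step 9
Reactants: 13 (6S,10R)-10-bromo-11,11-dimethyl-7-methylidenespiro[5.5]undec-1-en-3-one
Product: 15 (2S,6S,10R)-2,10-dibromo-11,11-dimethyl-7-methylidenespiro[5.5]undecan-3-one, via silyl enol ether 14 (not isolated)
Conditions: Cu(OAc)2 (5 mol %), 1,2-bis(diphenylphosphino)benzene (5 mol %), (EtO)2MeSiH (1.2 equiv), toluene, 0 °C; then NBS, THF, −78 °C; then LiBr (20 mol %), acetone, rt
Reagents that add atoms: N-bromosuccinimide O=C1CCC(=O)N1Br
Why: Conjugate reduction of the remaining enone gives the silyl enol ether regiospecifically on that arm, NBS brominates it in preference to the much less nucleophilic 1,1-disubstituted alkene, and bromide-mediated equilibration gives the equatorial bromide, cis to the gem-dimethyl carbon of ring B (S); conjugate reduction followed by α-bromination of a silyl enol ether.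

Step 10
Reactants: 15 (2S,6S,10R)-2,10-dibromo-11,11-dimethyl-7-methylidenespiro[5.5]undecan-3-one
Product: 16 (2S,3S,6S,10R)-2,10-dibromo-3,11,11-trimethyl-7-methylidenespiro[5.5]undecan-3-ol
Conditions: AlMe3 (3 equiv), toluene, −78 to 0 °C
Reagents that add atoms: trimethylaluminium C[Al](C)C
Why: Excess AlMe3 in a hydrocarbon solvent delivers methyl along the axial trajectory of the cyclohexanone, giving the equatorial tertiary alcohol trans to the neighbouring bromine (S) and leaving both alkyl bromides intact; 1,2-addition of an organoaluminium reagent.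

Step 11
Reactants: 16 (2S,3S,6S,10R)-2,10-dibromo-3,11,11-trimethyl-7-methylidenespiro[5.5]undecan-3-ol
Product: 17 (2S,3S,6S,10R)-2,10-dibromo-3-chloro-3,11,11-trimethyl-7-methylidenespiro[5.5]undecane
Conditions: SOCl2, 2,6-di-tert-butyl-4-methylpyridine, CH2Cl2, −40 to 0 °C
Reagents that add atoms: thionyl chloride O=S(Cl)Cl
Why: The tertiary chlorosulfite ionises with participation of the vicinal bromine and chloride re-enters at the tertiary carbon anti to bromine, so the exchange proceeds with overall retention (S), while the hindered base keeps HCl away from the exocyclic alkene; deoxychlorination with neighbouring-group participation.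

Step 12
Reactants: 17 (2S,3S,6S,10R)-2,10-dibromo-3-chloro-3,11,11-trimethyl-7-methylidenespiro[5.5]undecane
Product: 18 (2S,3S,6S,8R,10R)-2,10-dibromo-3-chloro-3,11,11-trimethyl-7-methylidenespiro[5.5]undecan-8-ol
Conditions: SeO2 (0.5 equiv), t-BuOOH, CH2Cl2, rt
Reagents that add atoms: selenium dioxide O=[Se]=O; tert-butyl hydroperoxide CC(C)(C)OO
Why: The only allylic C–H bonds of the 1,1-disubstituted alkene are at C8, and the ene reaction followed by [2,3]-sigmatropic shift of the allylseleninic acid delivers oxygen axially, trans to the equatorial ring B bromine (R); Riley allylic oxidation.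

**Compound list**

1 | 3-methylbut-2-en-1-ol | CC(C)=CCO | starting material
2 | (2R)-2-bromo-3-chloro-3-methylbutan-1-ol | OC[C@@H](Br)C(C)(C)Cl | intermediate
3 | phenol | Oc1ccccc1 | starting material
4 | (phenoxy)tri(propan-2-yl)silane | CC(C)[Si](Oc1ccccc1)(C(C)C)C(C)C | intermediate
5 | (2S)-2-bromo-3-methyl-3-{4-[tri(propan-2-yl)silyloxy]phenyl}butan-1-ol | OC[C@@H](Br)C(C)(C)c1ccc(O[Si](C(C)C)(C(C)C)C(C)C)cc1 | intermediate
6 | (2S)-2-bromo-3-methyl-3-{4-[tri(propan-2-yl)silyloxy]phenyl}butyl trifluoromethanesulfonate | O=S(=O)(OC[C@@H](Br)C(C)(C)c1ccc(O[Si](C(C)C)(C(C)C)C(C)C)cc1)C(F)(F)F | intermediate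
7 | 1-(trimethylsilyl)prop-1-yne | CC#C[Si](C)(C)C | starting material
8 | 3-lithio-1-(trimethylsilyl)prop-1-yne | [Li]CC#C[Si](C)(C)C | intermediate (not isolated)
9 | {(5R)-5-bromo-6-methyl-6-{4-[tri(propan-2-yl)silyloxy]phenyl}hept-1-yn-1-yl}trimethylsilane | C[Si](C)(C)C#CCC[C@@H](Br)C(C)(C)c1ccc(O[Si](C(C)C)(C(C)C)C(C)C)cc1 | intermediate
10 | 4-[(3R)-3-bromo-2-methylhept-6-yn-2-yl]phenol | C#CCC[C@@H](Br)C(C)(C)c1ccc(O)cc1 | intermediate
11 | (10R)-10-bromo-11,11-dimethyl-7-methylidenespiro[5.5]undeca-1,4-dien-3-one | C=C1CC[C@@H](Br)C(C)(C)C12C=CC(=O)C=C2 | intermediate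
12 | diethoxy(methyl){[(6S,10R)-10-bromo-11,11-dimethyl-7-methylidenespiro[5.5]undeca-1,3-dien-3-yl]oxy}silane | C=C1CC[C@@H](Br)C(C)(C)[C@]12CC=C(O[Si](C)(OCC)OCC)C=C2 | intermediate (not isolated)
13 | (6S,10R)-10-bromo-11,11-dimethyl-7-methylidenespiro[5.5]undec-1-en-3-one | C=C1CC[C@@H](Br)C(C)(C)[C@]12CCC(=O)C=C2 | intermediate
14 | diethoxy(methyl){[(6S,10R)-10-bromo-11,11-dimethyl-7-methylidenespiro[5.5]undec-2-en-3-yl]oxy}silane | C=C1CC[C@@H](Br)C(C)(C)[C@]12CCC(O[Si](C)(OCC)OCC)=CC2 | intermediate (not isolated)
15 | (2S,6S,10R)-2,10-dibromo-11,11-dimethyl-7-methylidenespiro[5.5]undecan-3-one | C=C1CC[C@@H](Br)C(C)(C)[C@]12CCC(=O)[C@@H](Br)C2 | intermediate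
16 | (2S,3S,6S,10R)-2,10-dibromo-3,11,11-trimethyl-7-methylidenespiro[5.5]undecan-3-ol | C=C1CC[C@@H](Br)C(C)(C)[C@]12CC[C@](C)(O)[C@@H](Br)C2 | intermediate
17 | (2S,3S,6S,10R)-2,10-dibromo-3-chloro-3,11,11-trimethyl-7-methylidenespiro[5.5]undecane | C=C1CC[C@@H](Br)C(C)(C)[C@]12CC[C@](C)(Cl)[C@@H](Br)C2 | intermediate
18 | (2S,3S,6S,8R,10R)-2,10-dibromo-3-chloro-3,11,11-trimethyl-7-methylidenespiro[5.5]undecan-8-ol | C=C1[C@H](O)C[C@@H](Br)C(C)(C)[C@]12CC[C@](C)(Cl)[C@@H](Br)C2 | target

**Step count**

Total step count: 12. Longest linear sequence: 11 steps (step 1, then steps 3 to 12); the phenol branch (step 2) joins at step 3. The fragments are small and commercial, so the sequence after the union is long relative to the branches.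

**Steps most likely to fail**

Step 7 (the proposed gold cyclisation). The cyclisation may lose to alkyne hydration, to ortho attack, or to acid-induced dienone–phenol rearrangement of 11. The fallback uses only known reaction types and avoids dearomatisation; it sets out from 2 and comes back at 13.
- Tf2O and 2,6-lutidine convert 2 into (2R)-2-bromo-3-chloro-3-methylbutyl trifluoromethanesulfonate F3.
- F3 alkylates the terminal carbon of the dianion of methyl acetoacetate (NaH, then n-BuLi, THF, −78 °C) to give methyl (6R)-6-bromo-7-chloro-7-methyl-3-oxooctanoate F4.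
- NaH and Tf2O give, through the chelated enolate, methyl (2Z,6R)-6-bromo-7-chloro-7-methyl-3-(trifluoromethanesulfonyloxy)oct-2-enoate F5.
- Coupling of F5 with Me3SiCH2MgCl under Pd(PPh3)4 catalysis gives methyl (2Z,6R)-6-bromo-7-chloro-7-methyl-3-[(trimethylsilyl)methyl]oct-2-enoate F6.
- Solvolysis of F6 in (CF3)2CHOH with 2,6-di-tert-butylpyridine lets the allylsilane capture the bromonium ion through a chair transition state, closing ring B as methyl (1S,3R)-3-bromo-2,2-dimethyl-6-methylidenecyclohexane-1-carboxylate F7.
- i-Bu2AlH at −78 °C gives (1S,3R)-3-bromo-2,2-dimethyl-6-methylidenecyclohexane-1-carbaldehyde F8.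
- Base-catalysed Michael addition of F8 to methyl vinyl ketone, which enters anti to the pseudo-axial methyl group, gives (1S,3R)-3-bromo-2,2-dimethyl-6-methylidene-1-(3-oxobutyl)cyclohexane-1-carbaldehyde F9.
- Aldol condensation of F9 (pyrrolidine, AcOH) closes ring A to 13.

Step 3 (the Friedel–Crafts union). The bromonium ion may eliminate, be captured ortho, or be intercepted by the free hydroxyl before the arene reacts. The fallback replaces C–H substitution by silicon-directed ipso substitution; it sets out from 2 and comes back at 5.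
- 4-Bromophenol is silylated (i-Pr3SiCl, imidazole) to (4-bromophenoxy)tri(propan-2-yl)silane F1.
- Bromine–lithium exchange (n-BuLi, THF, −78 °C) and quenching with Me3SiCl give trimethyl{4-[tri(propan-2-yl)silyloxy]phenyl}silane F2.
- F2 takes up the bromonium ion derived from 2 in (CF3)2CHOH at its silicon-bearing carbon, which is the most nucleophilic position and the only one that leads to product, and loss of the silyl group gives 5 as a single regioisomer.

Step 8 (the catalyst-controlled desymmetrisation). The level of induction on this hindered dienone is not assured; reduction of the other arm would give the C6 epimer. The fallback moves the desymmetrisation to a chiral-base deprotonation; it sets out from 11 and comes back at 15.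
- Both enone double bonds are reduced with [(Ph3P)CuH]6 to the locally symmetric ketone (10R)-10-bromo-11,11-dimethyl-7-methylidenespiro[5.5]undecan-3-one F10.
- LiN[(R)-CH(Me)Ph]2 with Me3SiCl as internal quench (THF, −100 °C) removes one of the two diastereotopic axial α-hydrogens to give {[(6S,10R)-10-bromo-11,11-dimethyl-7-methylidenespiro[5.5]undec-2-en-3-yl]oxy}trimethylsilane F11.
- NBS, then LiBr equilibration, gives 15.

**Further compounds**

F1 | step 3 | (4-bromophenoxy)tri(propan-2-yl)silane | CC(C)[Si](Oc1ccc(Br)cc1)(C(C)C)C(C)C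
F2 | step 3 | trimethyl{4-[tri(propan-2-yl)silyloxy]phenyl}silane | CC(C)[Si](Oc1ccc(cc1)[Si](C)(C)C)(C(C)C)C(C)C
F3 | step 7 | (2R)-2-bromo-3-chloro-3-methylbutyl trifluoromethanesulfonate | O=S(=O)(OC[C@@H](Br)C(C)(C)Cl)C(F)(F)F
F4 | step 7 | methyl (6R)-6-bromo-7-chloro-7-methyl-3-oxooctanoate | COC(=O)CC(=O)CC[C@@H](Br)C(C)(C)Cl
F5 | step 7 | methyl (2Z,6R)-6-bromo-7-chloro-7-methyl-3-(trifluoromethanesulfonyloxy)oct-2-enoate | COC(=O)/C=C(\OS(=O)(=O)C(F)(F)F)CC[C@@H](Br)C(C)(C)Cl
F6 | step 7 | methyl (2Z,6R)-6-bromo-7-chloro-7-methyl-3-[(trimethylsilyl)methyl]oct-2-enoate | COC(=O)/C=C(\C[Si](C)(C)C)CC[C@@H](Br)C(C)(C)Cl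
F7 | step 7 | methyl (1S,3R)-3-bromo-2,2-dimethyl-6-methylidenecyclohexane-1-carboxylate | COC(=O)[C@H]1C(=C)CC[C@@H](Br)C1(C)C
F8 | step 7 | (1S,3R)-3-bromo-2,2-dimethyl-6-methylidenecyclohexane-1-carbaldehyde | O=C[C@H]1C(=C)CC[C@@H](Br)C1(C)C
F9 | step 7 | (1S,3R)-3-bromo-2,2-dimethyl-6-methylidene-1-(3-oxobutyl)cyclohexane-1-carbaldehyde | C=C1CC[C@@H](Br)C(C)(C)[C@]1(C=O)CCC(C)=O
F10 | step 8 | (10R)-10-bromo-11,11-dimethyl-7-methylidenespiro[5.5]undecan-3-one | C=C1CC[C@@H](Br)C(C)(C)C12CCC(=O)CC2
F11 | step 8 | {[(6S,10R)-10-bromo-11,11-dimethyl-7-methylidenespiro[5.5]undec-2-en-3-yl]oxy}trimethylsilane | C=C1CC[C@@H](Br)C(C)(C)[C@]12CCC(O[Si](C)(C)C)=CC2
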